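**Plan**

1. Numbering: C1 (isopropenyl)–C2–C3–C4(Me)–C5(OAc)–C6–C7–C8(Me)–C9–C10(=O)–C11–C12(Me)–C13(OAc)–C14. Retrosynthesis cuts, in order: the acetates; the ring bond C4–C5 (α-methylene carbinol from a C4 alkenyl triflate and a C5 aldehyde, Ni/Cr); the C10 carbonyl back to a C10≡C11 alkyne; C12–C13 (allenylindium + aldehyde).
2. Enabling feature: C13–C14–C1–C2–C3–C4, with isopropenyl on C1 and methyl on C4, are the six ring carbons of limonene. Cleaving its ring C=C (as the 1,2-oxide) gives the C13 aldehyde and the C4 methyl ketone with C1 intact; because C4(Me) sits next to C5(O), that ketone is the latent alkenyl nucleophile for ring closure. C5–C10 with the C8 methyl is (S)-citronellal.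
3. Forward: keto aldehyde + citronellal-derived propargylic mesylate → open chain C5…C4; gold closes a C13–O–C10 methyl ketal (temporary five-membered ring that fixes the carbonyl at C10 and masks OH and ketone during enol triflation); unmasking; Mitsunobu acetate; 14-membered ring closure at C4–C5; hydrogenation; acetylation.
4. Stereochemistry: C1 and C8 are bought. C12 comes from a Noyori reduction carried through the allene (net inversion); C13 is set anti by the cyclic transition state and inverted to syn in the Mitsunobu step. C5 is set by the chiral chromium ligand and C4 is relayed from C5 by hydroxyl-directed hydrogenation (anti).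

Key step: step 12

Remark 1: the ligand antipodes named in steps 12 and 13 (and the CBS antipode in the first fallback) are assumed to be those matched to the 5S carbinol; if the sense is opposite, the mirror-image ligand is used and nothing else changes.
Remark 2: (4S)-limonene 1,2-oxide is taken as the commercial cis/trans mixture; both isomers converge in step 1. The ketal carbon C10 in 15–17 is an inconsequential anomer mixture and is left undefined in the SMILES.

Step 1
Reactants: 1 (4S)-limonene 1,2-oxide (cis/trans mixture)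
Product: 3 (3S)-6-oxo-3-(prop-1-en-2-yl)heptanal, via (4S)-p-menth-8-ene-1,2-diol 2 (not isolated)
Conditions: H5IO6, THF/H2O, 0 °C → rt
Reagents that add atoms: water O
Why: acid-promoted epoxide hydrolysis followed by periodate glycol cleavage (Malaprade reaction) cuts the former ring C–C bond, so both epoxide isomers should converge on one keto aldehyde with the remote stereocentre (target C1) untouched.

Step 2
Reactants: 4 (S)-citronellal
Product: 5 (4S)-4,8-dimethylnon-7-en-1-yne
Conditions: Ohira–Bestmann reagent, K2CO3, MeOH, 0 °C → rt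
Reagents that add atoms: dimethyl (1-diazo-2-oxopropyl)phosphonate COP(=O)(OC)C(=[N+]=[N-])C(C)=O
Why: Seyferth–Gilbert homologation (Ohira–Bestmann variant) turns the aldehyde into the terminal alkyne (C10≡C11) under mild base that should not affect the β-stereocentre (target C8).

Step 3
Reactants: 5 (4S)-4,8-dimethylnon-7-en-1-yne
Product: 7 (4S)-7,7-dimethoxy-4-methylhept-1-yne, via (4S)-4-methylhept-6-ynal 6 (not isolated)
Conditions: O3, CH2Cl2/MeOH, −78 °C (indicator end point); Me2S; then HC(OMe)3, TsOH (cat.), rt
Reagents that add atoms: trimethyl orthoformate COC(OC)OC (both methoxy groups of 7); ozone [O-][O+]=O (carbonyl oxygen of 6 only)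
Why: ozonolysis should take the electron-rich trisubstituted alkene well before the terminal alkyne, and acetalisation of the crude aldehyde masks the future C5 aldehyde for the organometallic steps.

Step 4
Reactants: 7 (4S)-7,7-dimethoxy-4-methylhept-1-yne
Product: 9 (6S)-9,9-dimethoxy-6-methylnon-3-yn-2-one, via lithium acetylide 8 (not isolated)
Conditions: n-BuLi, THF, −78 °C; MeC(O)N(OMe)Me, −78 → 0 °C
Reagents that add atoms: N-methoxy-N-methylacetamide CC(=O)N(C)OC
Why: Weinreb acylation of the lithium acetylide stops at the ynone because the chelated tetrahedral adduct survives until work-up.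

Step 5
Reactants: 9 (6S)-9,9-dimethoxy-6-methylnon-3-yn-2-one
Product: 10 (2S,6S)-9,9-dimethoxy-6-methylnon-3-yn-2-ol
Conditions: RuCl[(S,S)-TsDPEN](p-cymene) (1 mol%), i-PrOH, rt
Reagents that add atoms: none
Why: Noyori asymmetric transfer hydrogenation of an alkynyl ketone, in which the (S,S)-catalyst should give the (S)-carbinol with high ee; this centre carries the information for C12.

Step 6
Reactants: 10 (2S,6S)-9,9-dimethoxy-6-methylnon-3-yn-2-ol
Product: 11 (2S,6S)-9,9-dimethoxy-6-methylnon-3-yn-2-yl methanesulfonate
Conditions: MsCl, Et3N, CH2Cl2, −40 → 0 °C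
Reagents that add atoms: methanesulfonyl chloride CS(=O)(=O)Cl
Why: O-sulfonylation with retention gives the propargylic leaving group needed for SN2′ oxidative addition.

Step 7
Reactants: 3 (3S)-6-oxo-3-(prop-1-en-2-yl)heptanal; 11 (2S,6S)-9,9-dimethoxy-6-methylnon-3-yn-2-yl methanesulfonate
Product: 13 (5S,7S,8R,12S)-7-hydroxy-15,15-dimethoxy-8,12-dimethyl-5-(prop-1-en-2-yl)pentadec-9-yn-2-one, via allenylindium 12 (not isolated)
Conditions: Pd(dppf)Cl2 (5 mol%), InI, THF/HMPA 3:1, rt
Reagents that add atoms: none
Why: Marshall propargylation, in which Pd(0) displaces the mesylate anti-SN2′, the allenylpalladium is transmetallated to indium, and the allenylindium adds to the aldehyde (not the methyl ketone) through a cyclic SE2′ transition state; the carbinol centre is thereby transferred with net inversion to C12 (R) and the closed transition state should set C13 anti to it (13S).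

Step 8
Reactants: 13 (12,13-anti homopropargylic alcohol)
Product: 15 2,3-trans cyclic methyl ketal (5-methoxy-3-methyloxolane: ring O–C13–C12–C11–C10(OMe), C13 bearing the limonene-derived chain, C10 the citronellal-derived chain), via cyclic enol ether 14 (not isolated)
Conditions: Ph3PAuCl/AgOTf (2 mol%), PPTS (cat.), MeOH, rt; Et3N quench
Reagents that add atoms: methanol CO
Why: gold(I) activation of the alkyne lets the C13 hydroxyl attack C10 (5-endo-dig, the only ring size open to it) and methanol adds to the enol ether (gold-catalysed cycloisomerisation–hydroalkoxylation of homopropargylic alcohols), which fixes the carbonyl at C10 and ties OH and latent ketone into a base-stable temporary ring.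

Step 9
Reactants: 15 cyclic methyl ketal with free C4 methyl ketone
Product: 17 C4 alkenyl triflate (2-triflyloxy-1-alkene) of 15, via lithium enolate 16 (not isolated)
Conditions: LDA, THF, −78 °C; Comins' reagent, −78 → 0 °C
Reagents that add atoms: N-(5-chloropyridin-2-yl)-bis(trifluoromethanesulfonyl)imide (Comins' reagent) Clc1ccc(nc1)N(S(=O)(=O)C(F)(F)F)S(=O)(=O)C(F)(F)F
Why: kinetic deprotonation of the methyl ketone at the methyl group and O-sulfonylation of the enolate should give the 1,1-disubstituted alkenyl triflate, the C4 ketone being the only enolisable carbonyl while C10 is locked in the ketal.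

Step 10
Reactants: 17 ketal alkenyl triflate
Product: 18 seco hydroxy keto aldehyde (C5 aldehyde, C10 ketone, 13S hydroxyl, C4 alkenyl triflate; 1S,8S,12R,13S in target numbering)
Conditions: 1 M HCl, THF, rt
Reagents that add atoms: water O
Why: dilute acid hydrolyses the cyclic ketal and the dimethyl acetal in one operation, while alkenyl triflate and isopropenyl group should survive these conditions.

Step 11
Reactants: 18 seco hydroxy keto aldehyde
Product: 19 seco (13R)-acetate (C5 aldehyde, C10 ketone, C4 alkenyl triflate; 1S,8S,12R,13R)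
Conditions: PPh3, DIAD, AcOH, toluene, 0 °C → rt
Reagents that add atoms: acetic acid CC(=O)O
Why: Mitsunobu esterification, in which acetate displaces the alkoxyphosphonium by SN2, should invert C13 to R (12,13-syn) and install the natural acetate in the same step.

Step 12
Reactants: 19 seco (13R)-acetate
Product: 21 (1S,5S,8S,12R,13R)-13-acetoxy-5-hydroxy-8,12-dimethyl-4-methylidene-1-(prop-1-en-2-yl)cyclotetradecan-10-one (target numbering), via alkenylchromium(III) 20 (not isolated)
Conditions: CrCl2 (6 equiv), NiCl2 (2 mol%), Kishi's (R)-valinol-derived oxazoline–sulfonamide ligand (6.6 equiv), Et3N, LiCl, degassed THF/MeCN, rt, syringe-pump addition to about 2 mM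
Reagents that add atoms: none
Why: Ni(0) formed in situ inserts into the C4–OTf bond, the alkenylnickel transmetallates to Cr(III), and the alkenylchromium(III) adds to the C5 aldehyde to give the chromium alkoxide of the α-methylene carbinol (Nozaki–Hiyama–Kishi reaction; closest precedent: Ni/Cr macrocyclisations of alkenyl halides and triflates onto aldehydes in terpenoid and macrolide work). The 14-membered carbocycle closes in a 14-exo-trig sense, C4 attacking the exocyclic C5=O. The new C5 stereocentre is controlled by the chiral sulfonamide ligand on chromium (reagent control over the weak bias of the flexible seco chain). The step needs selectivity for the aldehyde over the C10 ketone and the C13 acetate, which the low basicity and aldehyde preference of organochromium(III) reagents should secure, and cyclisation over oligomerisation, which slow addition at high dilution should secure; the isopropenyl group is inert. The 1,1-disubstituted alkene left at C4 is the handle through which the C5 hydroxyl relays the C4 methyl stereocentre in the next step.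

Step 13
Reactants: 21 macrocyclic α-methylene carbinol
Product: 22 (1S,4R,5S,8S,12R,13R)-13-acetoxy-5-hydroxy-4,8,12-trimethyl-1-(prop-1-en-2-yl)cyclotetradecan-10-one (target numbering)
Conditions: Ru(OAc)2[(R)-BINAP] (2 mol%), H2 (10 atm), MeOH, rt
Reagents that add atoms: none
Why: hydroxyl-directed hydrogenation with a Ru–BINAP dicarboxylate, which reduces olefins carrying a coordinating allylic hydroxyl and should leave the isopropenyl group (no hydroxyl in reach) and the ketone alone; hydrogen is delivered to the alkene face next to the Ru-bound C5–O, giving the 4,5-anti product (4R) with the BINAP antipode matched to the 5S carbinol.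

Step 14
Reactants: 22 macrocyclic 5-hydroxy 13-acetate
Product: 23 target, (1S,4R,5S,8S,12R,13R)-5,13-diacetoxy-4,8,12-trimethyl-1-(prop-1-en-2-yl)cyclotetradecan-10-one (target numbering)
Conditions: Ac2O, pyridine, DMAP (cat.), CH2Cl2, rt
Reagents that add atoms: acetic anhydride CC(=O)OC(C)=O
Why: DMAP-catalysed O-acylation of the remaining secondary alcohol with retention should complete the diacetate.

**Compound list**

1 | (4S)-limonene 1,2-oxide, cis/trans mixture | C=C(C)[C@H]1CCC2(C)OC2C1 | starting material
2 | (4S)-p-menth-8-ene-1,2-diol | C=C(C)[C@H]1CCC(C)(O)C(O)C1 | intermediate (not isolated)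
3 | (3S)-6-oxo-3-(prop-1-en-2-yl)heptanal | C=C(C)[C@H](CC=O)CCC(C)=O | intermediate
4 | (S)-citronellal | CC(C)=CCC[C@H](C)CC=O | starting material
5 | (4S)-4,8-dimethylnon-7-en-1-yne | CC(C)=CCC[C@H](C)CC#C | intermediate
6 | (4S)-4-methylhept-6-ynal | O=CCC[C@H](C)CC#C | intermediate (not isolated)
7 | (4S)-7,7-dimethoxy-4-methylhept-1-yne | COC(OC)CC[C@H](C)CC#C | intermediate
8 | lithium acetylide of 7 | COC(OC)CC[C@H](C)CC#C[Li] | intermediate (not isolated)
9 | (6S)-9,9-dimethoxy-6-methylnon-3-yn-2-one | COC(OC)CC[C@H](C)CC#CC(C)=O | intermediate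
10 | (2S,6S)-9,9-dimethoxy-6-methylnon-3-yn-2-ol | COC(OC)CC[C@H](C)CC#C[C@H](C)O | intermediate
11 | (2S,6S)-9,9-dimethoxy-6-methylnon-3-yn-2-yl methanesulfonate | COC(OC)CC[C@H](C)CC#C[C@H](C)OS(C)(=O)=O | intermediate
12 | allenylindium(III) iodide mesylate derived from 11 (axially chiral; axis not encoded) | COC(OC)CC[C@H](C)CC(=C=CC)[In](I)OS(C)(=O)=O | intermediate (not isolated)
13 | (5S,7S,8R,12S)-7-hydroxy-15,15-dimethoxy-8,12-dimethyl-5-(prop-1-en-2-yl)pentadec-9-yn-2-one (12,13-anti in target numbering) | COC(OC)CC[C@H](C)CC#C[C@@H](C)[C@@H](O)C[C@@H](C(C)=C)CCC(C)=O | intermediate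
14 | 2,3-trans-2,3-dihydrofuran (cyclic enol ether O–C10=C11) from 13 | COC(OC)CC[C@H](C)CC1=C[C@@H](C)[C@@H](O1)C[C@@H](C(C)=C)CCC(C)=O | intermediate (not isolated)
15 | 2,3-trans cyclic methyl ketal (C10 anomers) with C4 methyl ketone | COC(OC)CC[C@H](C)CC1(OC)C[C@@H](C)[C@@H](O1)C[C@@H](C(C)=C)CCC(C)=O | intermediate
16 | lithium enolate (terminal) of 15 | COC(OC)CC[C@H](C)CC1(OC)C[C@@H](C)[C@@H](O1)C[C@@H](C(C)=C)CCC(=C)O[Li] | intermediate (not isolated)
17 | C4 alkenyl triflate of 15 | COC(OC)CC[C@H](C)CC1(OC)C[C@@H](C)[C@@H](O1)C[C@@H](C(C)=C)CCC(=C)OS(=O)(=O)C(F)(F)F | intermediate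
18 | seco hydroxy keto aldehyde (1S,8S,12R,13S) | O=CCC[C@H](C)CC(=O)C[C@@H](C)[C@@H](O)C[C@@H](C(C)=C)CCC(=C)OS(=O)(=O)C(F)(F)F | intermediate
19 | seco (13R)-acetate (1S,8S,12R,13R) | O=CCC[C@H](C)CC(=O)C[C@@H](C)[C@H](OC(C)=O)C[C@@H](C(C)=C)CCC(=C)OS(=O)(=O)C(F)(F)F | intermediate
20 | alkenylchromium(III) dichloride derived from 19 | O=CCC[C@H](C)CC(=O)C[C@@H](C)[C@H](OC(C)=O)C[C@@H](C(C)=C)CCC(=C)[Cr](Cl)Cl | intermediate (not isolated)
21 | (1S,5S,8S,12R,13R)-13-acetoxy-5-hydroxy-8,12-dimethyl-4-methylidene-1-(prop-1-en-2-yl)cyclotetradecan-10-one | C=C(C)[C@H]1CCC(=C)[C@@H](O)CC[C@H](C)CC(=O)C[C@@H](C)[C@H](OC(C)=O)C1 | intermediate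
22 | (1S,4R,5S,8S,12R,13R)-13-acetoxy-5-hydroxy-4,8,12-trimethyl-1-(prop-1-en-2-yl)cyclotetradecan-10-one | C=C(C)[C@H]1CC[C@@H](C)[C@@H](O)CC[C@H](C)CC(=O)C[C@@H](C)[C@H](OC(C)=O)C1 | intermediate
23 | (1S,4R,5S,8S,12R,13R)-5,13-diacetoxy-4,8,12-trimethyl-1-(prop-1-en-2-yl)cyclotetradecan-10-one | C=C(C)[C@H]1CC[C@@H](C)[C@@H](OC(C)=O)CC[C@H](C)CC(=O)C[C@@H](C)[C@H](OC(C)=O)C1 | target

**Totals and risks**

Total steps: 14. Longest linear sequence: 13 (steps 2–14, from (S)-citronellal).

Steps most likely to fail:

Step 12. The process at risk is facial discrimination at C5 by the chromium ligand, which the flexible seco chain may override, together with intermolecular coupling competing with ring closure. Fallback (reagent-controlled addition replaced by oxidation and asymmetric reduction): 19 is cyclised with achiral CrCl2/NiCl2 in DMF at high dilution to a mixture of 21 and its C5 epimer, the (5R)-α-methylene carbinol F1. The mixture is oxidised with MnO2, which should touch only the allylic alcohol, to the macrocyclic α-methylene ketone F2. F2 is reduced with (R)-Me-CBS/catecholborane at −78 °C, where the enone carbonyl should react well before the dialkyl ketone at C10, and the route is rejoined at 21.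

Step 11. The process at risk is SN2 displacement at a secondary carbinol next to a methyl branch and γ to a ketone: elimination, or capture of the alkoxyphosphonium by the C10 carbonyl oxygen, may compete with acetate. Fallback (inversion moved ahead of the ketone): 13 is inverted with 4-nitrobenzoic acid, PPh3 and DIAD to the (13R)-4-nitrobenzoate F3, and K2CO3/MeOH releases the 12,13-syn homopropargylic alcohol F4. The gold step (as step 8) gives the 2,3-cis cyclic methyl ketal F5, enol triflation (as step 9) gives its C4 alkenyl triflate F6, and dilute acid (as step 10) gives the (13R)-hydroxy keto aldehyde F7. Ac2O/pyridine acetylates F7 with retention to 19.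

Step 9. The process at risk is regiocontrol in the kinetic deprotonation (enolisation toward C3) and clean O-sulfonylation of the enolate. Fallback (regiochemistry fixed by a hydrazone dianion instead of an enolate): 15 is condensed with 2,4,6-triisopropylbenzenesulfonyl hydrazide to the trisylhydrazone F8. n-BuLi/TMEDA (Shapiro reaction, deprotonation at the methyl group) followed by iodine gives the 2-iodo-1-alkene ketal F9. Dilute acid gives the iodo hydroxy keto aldehyde F10, Mitsunobu acetylation (as step 11) gives the iodo (13R)-acetate F11, and Ni/Cr ring closure of F11 under the conditions of step 12 rejoins the route at 21.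

**Further compounds**

F1 | step 12 | (5R)-epimer of 21 | C=C(C)[C@H]1CCC(=C)[C@H](O)CC[C@H](C)CC(=O)C[C@@H](C)[C@H](OC(C)=O)C1
F2 | step 12 | (1S,8S,12R,13R)-13-acetoxy-8,12-dimethyl-4-methylidene-1-(prop-1-en-2-yl)cyclotetradecane-5,10-dione | C=C(C)[C@H]1CCC(=C)C(=O)CC[C@H](C)CC(=O)C[C@@H](C)[C@H](OC(C)=O)C1
F3 | step 11 | (13R)-4-nitrobenzoate from 13 (inverted ester) | COC(OC)CC[C@H](C)CC#C[C@@H](C)[C@H](OC(=O)c1ccc(cc1)[N+](=O)[O-])C[C@@H](C(C)=C)CCC(C)=O
F4 | step 11 | 12,13-syn homopropargylic alcohol (C13 epimer of 13) | COC(OC)CC[C@H](C)CC#C[C@@H](C)[C@H](O)C[C@@H](C(C)=C)CCC(C)=O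
F5 | step 11 | 2,3-cis cyclic methyl ketal (C13 epimer of 15) | COC(OC)CC[C@H](C)CC1(OC)C[C@@H](C)[C@H](O1)C[C@@H](C(C)=C)CCC(C)=O
F6 | step 11 | C4 alkenyl triflate of F5 | COC(OC)CC[C@H](C)CC1(OC)C[C@@H](C)[C@H](O1)C[C@@H](C(C)=C)CCC(=C)OS(=O)(=O)C(F)(F)F
F7 | step 11 | (13R)-hydroxy keto aldehyde (C13 epimer of 18) | O=CCC[C@H](C)CC(=O)C[C@@H](C)[C@H](O)C[C@@H](C(C)=C)CCC(=C)OS(=O)(=O)C(F)(F)F
F8 | step 9 | 2,4,6-triisopropylbenzenesulfonyl hydrazone of 15 | COC(OC)CC[C@H](C)CC1(OC)C[C@@H](C)[C@@H](O1)C[C@@H](C(C)=C)CCC(C)=NNS(=O)(=O)c1c(C(C)C)cc(C(C)C)cc1C(C)C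
F9 | step 9 | C4 alkenyl iodide (2-iodo-1-alkene) analogue of 17 | COC(OC)CC[C@H](C)CC1(OC)C[C@@H](C)[C@@H](O1)C[C@@H](C(C)=C)CCC(I)=C
F10 | step 9 | iodo analogue of 18 | O=CCC[C@H](C)CC(=O)C[C@@H](C)[C@@H](O)C[C@@H](C(C)=C)CCC(I)=C
F11 | step 9 | iodo analogue of 19 | O=CCC[C@H](C)CC(=O)C[C@@H](C)[C@H](OC(C)=O)C[C@@H](C(C)=C)CCC(I)=C
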